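Rings C and D are cut back together to an AB-bicyclic 1,7-enyne. The feature exploited is ring D: a cyclopentane whose C9 and ester-bearing quaternary C13 are shared with ring C and whose C10 carries the isopropyl group, that is, a cyclopentenone made from an isopropyl alkyne (C9≡C10), a 2-substituted acrylate (C13=C12) and CO (C11). One intramolecular Pauson–Khand reaction forms C9–C13, C10–C11 and C11–C12, closes both rings and sets C13. Its precursor 27 is a 5-8 bicycle carrying the alkynyl arm on the silylated carbinol C7 and the acrylate arm on C15; it is built by ring-closing metathesis and oxidative transposition.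

Key step: step 17

Numbering used below (a working numbering for this proposal): ring A = C1–C5 (C1 ring-fusion CH; C2 CH–CH3; C3, C4 CH2; C5 sp2); ring B = C1, C5, C6 (sp2, CH3), C7 (carbinol), C15, C16 (CH–CH3), C17, C18; ring C = C7, C8, C9, C13, C14, C15; ring D = C9, C10 (isopropyl), C11, C12, C13 (CO2H). β is the face of the C7 oxygen, α the other face. The target has H-1, H-9, H-10 and the C2 methyl β, and H-15, the C16 methyl and the C13 carboxyl α.

Assumption: methyl hydrogen (R)-3-methylglutarate and (R)-pulegone are taken as commercial chiral-pool materials.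

Design of the precursor: the carbinol is carried as its triethylsilyl ether. The cyclisation product is a vinylogous aldol (O–C7–C8–C9=C10–C11=O), so the silyl group must survive until the enone is gone, and the bulkier axial group also disfavours the boat-like cyclisation mode. The acid is carried as the methyl ester of the commercial bromide and is released at the end by demethylation, not by saponification of the hindered angular ester.

**Route**

Step 1
Reactants: 1 methyl hydrogen (R)-3-methylglutarate
Product: 3 (4S)-4-methyloxan-2-one, via hydroxy acid 2 (not isolated)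
Conditions: LiBH4, THF, 0 → 40 °C; then aq. HCl (pH 1), 23 °C
Reagents that add atoms: none
Why: Chemoselective ester reduction then lactonisation: the acid is first converted into its lithium carboxylate, which LiBH4 does not reduce, the methyl ester is reduced to the alcohol, and acidification closes the δ-lactone, so that C7 stays at the acid level and C18 at the alcohol level while the C16 stereocentre is untouched.

Step 2
Reactants: 3 (4S)-4-methyloxan-2-one
Product: 4 (4S)-4-methyloxan-2-ol (lactol; both anomers)
Conditions: i-Bu2AlH (1.1 equiv), CH2Cl2, −78 °C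
Reagents that add atoms: none
Why: Partial reduction of a lactone with i-Bu2AlH: the tetrahedral aluminium acetal is stable at −78 °C and releases the lactol only on work-up, so over-reduction to the diol is avoided.

Step 3
Reactants: 4 (4S)-4-methyloxan-2-ol
Product: 5 (3R)-3-methylhex-5-en-1-ol
Conditions: Ph3PCH3Br, KOt-Bu, THF, 0 → 23 °C
Reagents that add atoms: methyltriphenylphosphonium bromide, C[P+](c1ccccc1)(c1ccccc1)c1ccccc1.[Br-]
Why: Wittig methylenation of the open hydroxy aldehyde in equilibrium with the lactol turns C7 into the terminal vinyl group needed for metathesis and frees the C18 hydroxyl.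

Step 4
Reactants: 5 (3R)-3-methylhex-5-en-1-ol
Product: 6 (4R)-6-iodo-4-methylhex-1-ene
Conditions: I2, PPh3, imidazole, CH2Cl2, 0 °C
Reagents that add atoms: iodine, II
Why: Appel-type iodination (PPh3/I2/imidazole) of an unhindered primary alcohol by SN2 displacement at C18, far from the C16 stereocentre.

Step 5
Reactants: 7 (R)-pulegone
Product: 9 methyl pulegenate (C1 epimers), via pulegone dibromide 8 (not isolated)
Conditions: Br2, Et2O, −10 °C; then NaOMe, MeOH, 65 °C
Reagents that add atoms: sodium methoxide, [Na+].[O-]C (bromine, BrBr, enters only intermediate 8)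
Why: Bromine addition to the enone alkene followed by Favorskii ring contraction: the α′ enolate closes to a cyclopropanone that methoxide opens to the cyclopentane ester, the second bromide is lost to restore the isopropylidene group, and the methyl-bearing stereocentre (the future C2) is not involved.

Step 6
Reactants: 9 methyl pulegenate
Product: 11 methyl (1S,2R)-2-methyl-5-oxocyclopentane-1-carboxylate, via secondary ozonide 10 (not isolated)
Conditions: O3, CH2Cl2, −78 °C; then Me2S, −78 → 23 °C
Reagents that add atoms: ozone, [O-][O+]=O
Why: Ozonolysis with reductive work-up cleaves the tetrasubstituted alkene to the C5 ketone, and the β-keto ester then settles through its enol as the trans isomer (ester on C1 anti to the C2 methyl).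

Step 7
Reactants: 11 methyl (1S,2R)-2-methyl-5-oxocyclopentane-1-carboxylate; 6 (4R)-6-iodo-4-methylhex-1-ene
Product: 12 methyl (2R)-2-methyl-1-[(3S)-3-methylhex-5-en-1-yl]-5-oxocyclopentane-1-carboxylate (both C1 epimers)
Conditions: K2CO3, DMF, 60 °C
Reagents that add atoms: none
Why: C-alkylation of the stabilised β-keto ester enolate with a primary iodide (acetoacetic ester alkylation) forms C1–C18; the configuration of the new quaternary C1 is of no consequence because the ester is removed in step 8.

Step 8
Reactants: 12 alkylated β-keto ester
Product: 13 (2S,3R)-3-methyl-2-[(3S)-3-methylhex-5-en-1-yl]cyclopentan-1-one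
Conditions: LiCl, H2O, DMSO, 150 °C
Reagents that add atoms: none
Why: Krapcho dealkoxycarbonylation (chloride attack on the methyl group, loss of CO2, protonation of the enolate); C1 is epimerisable and settles under the hot, mildly basic conditions with the side chain trans to the C2 methyl, the thermodynamically preferred 2,3-trans cyclopentanone.

Step 9
Reactants: 13 (2S,3R)-3-methyl-2-[(3S)-3-methylhex-5-en-1-yl]cyclopentan-1-one; 14 isopropenylmagnesium bromide
Product: 15 (1R,2S,3R)-3-methyl-2-[(3S)-3-methylhex-5-en-1-yl]-1-(prop-1-en-2-yl)cyclopentan-1-ol (expected major carbinol epimer)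
Conditions: LaCl3·2LiCl (0.3 equiv), THF, 0 °C
Reagents that add atoms: none
Why: Grignard 1,2-addition to the ketone, with the lanthanum salt suppressing enolisation of the cyclopentanone; attack anti to the C1 side chain should dominate, but the C5 configuration is erased in step 11 and either epimer serves.

Step 10
Reactants: 15 isopropenyl carbinol
Product: 16 bicyclic tertiary allylic alcohol [(1R,5S,8S,9R,2Z)-2,5,9-trimethylbicyclo[6.3.0]undec-2-en-1-ol; OH on C5, C6=C7 in ring B]
Conditions: second-generation Hoveyda–Grubbs catalyst (10 mol %), PhMe (high dilution), 80 °C, argon sparge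
Reagents that add atoms: none
Why: Ring-closing metathesis: the catalyst loads on the unhindered terminal alkene and closes onto the isopropenyl group, forming C6=C7 as a Z-trisubstituted alkene in the eight-membered ring B with loss of ethylene, the cyclopentane holding the two arms on adjacent carbons and high dilution disfavouring oligomers.

Step 11
Reactants: 16 bicyclic tertiary allylic alcohol
Product: 17 AB enone [(5S,8S,9R)-2,5,9-trimethylbicyclo[6.3.0]undec-1-en-3-one; C7=O, C5=C6]
Conditions: [C5H5NH][CrO3Cl], 4 Å molecular sieves, CH2Cl2, 23 °C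
Reagents that add atoms: pyridinium chlorochromate, [O-][Cr](=O)(=O)Cl.c1cc[nH+]cc1 (the carbonyl oxygen is delivered from chromium in the [3,3] shift)
Why: Oxidative 1,3-transposition of a tertiary allylic alcohol (Dauben–Babler oxidation): the chromate ester of the C5 alcohol shifts by a [3,3] rearrangement to C7 and is oxidised there, which gives the C7 ketone and the tetrasubstituted C5=C6 alkene, whose geometry is fixed by ring B.

Step 12
Reactants: 17 AB enone; 18 methyl 2-(bromomethyl)acrylate
Product: 20 α′-alkylated enone [methyl 2-{[(4R,5S,8S,9R)-2,5,9-trimethyl-3-oxobicyclo[6.3.0]undec-1-en-4-yl]methyl}prop-2-enoate; arm on C15 β], via cross-conjugated lithium enolate 19 (not isolated)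
Conditions: LiN(i-Pr)2, THF, −78 °C; then 18, −78 → −40 °C
Reagents that add atoms: none
Why: Kinetic deprotonation at the α′ carbon C15 and alkylation of the enolate with the allylic bromide (direct or by addition–elimination, same product) forms C15–C14; the electrophile should enter on the β face, anti to the adjacent α-methyl on C16 (1,2-induction, peripheral attack on the medium ring), and C15 remains epimerisable should correction towards the 15,16-trans isomer be needed.

Step 13
Reactants: 21 3-methylbut-1-yne
Product: 23 4-methylpent-2-yn-1-ol, via lithium acetylide 22 (not isolated)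
Conditions: n-BuLi, THF, −78 °C; then (CH2O)n, −78 → 23 °C
Reagents that add atoms: paraformaldehyde (as formaldehyde), C=O
Why: Deprotonation of the terminal alkyne and 1,2-addition of the lithium acetylide to formaldehyde gives the propargylic alcohol that supplies C8–C10 and the isopropyl group.

Step 14
Reactants: 23 4-methylpent-2-yn-1-ol
Product: 24 1-bromo-4-methylpent-2-yne
Conditions: PBr3, pyridine (cat.), Et2O, 0 °C
Reagents that add atoms: phosphorus tribromide, BrP(Br)Br
Why: Bromination of a primary propargylic alcohol with PBr3 by SN2 displacement of the phosphite ester.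

Step 15
Reactants: 20 α′-alkylated enone; 24 1-bromo-4-methylpent-2-yne
Product: 26 tertiary homopropargylic alcohol (β-OH and α-(4-methylpent-2-yn-1-yl) on C7), via allenylzinc bromide 25 (not isolated)
Conditions: Zn dust, THF, 0 °C; then 20, 0 °C
Reagents that add atoms: none
Why: Barbier-type propargylation: the organozinc reacts as the allenyl isomer through a cyclic SE2′ transition state, bonding through its unsubstituted CH2 terminus (the only uncongested mode at this hindered ketone) to form C7–C8 and the internal alkyne, chemoselectively at the ketone, not the ester; the C7 stereocentre is set by attack on the α face, anti to the β-oriented C15 arm, which leaves the hydroxyl β and C8 trans to C14, and a cold quench keeps the tertiary alkoxide from lactonising onto the ester.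

Step 16
Reactants: 26 tertiary homopropargylic alcohol
Product: 27 triethylsilyl ether (AB-bicyclic 1,7-enyne)
Conditions: Et3SiOTf, 2,6-lutidine, CH2Cl2, −40 → 0 °C
Reagents that add atoms: triethylsilyl trifluoromethanesulfonate, CC[Si](CC)(CC)OS(=O)(=O)C(F)(F)F
Why: Silylation of a hindered tertiary alcohol with a silyl triflate and a hindered pyridine base; the triethylsilyl ether blocks retro-addition and lactonisation and survives as far as step 20.

Step 17
Reactants: 27 triethylsilyl ether (1,7-enyne); 28 carbon monoxide
Product: 29 tetracyclic cyclopentenone (C9=C10 with isopropyl on C10, C11=O, α-CO2CH3 on C13, β-OSiEt3 on C7)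
Conditions: Co2(CO)8 (30 mol %), tetramethylthiourea, CO (1 atm), PhMe, 80 °C
Reagents that add atoms: none
Why: Cobalt binds the C9≡C10 alkyne, the acrylate alkene C13=C12 then coordinates and inserts into the Co–C9 bond (forming C9–C13), CO inserts into the Co–C12 bond and reductive elimination joins C11 to C10, releasing the cyclopentenone and the catalyst. The closest known reaction is the intramolecular Pauson–Khand cyclisation of 1,7-enynes and of enynes whose alkene is a 2-substituted acrylate; β-hydride loss from the metallacycle, the usual failure of electron-poor alkenes, is impossible here because C13 bears no hydrogen. Ring C closes in a 6-exo mode (C9 attacks C13 through the four-atom tether C8–C7–C15–C14) and ring D closes as the five-membered metallacycle that becomes the cyclopentenone. The one new stereocentre, C13, is controlled by the chair-like tether: the ring B bonds at C7 and C15 stay equatorial, the C7 oxygen is axial on the β face, C12 has to lie in the plane of the forming five-membered ring, and the ester is therefore axial on the α face. The step needs this facial selectivity and reaction at the acrylate only; the trans arrangement of the two arms set in steps 12 and 15, the fully substituted C7 with its bulky axial silyloxy group (which favours the reactive rotamer and penalises the boat-like alternative) and the inertness of the tetrasubstituted C5=C6 alkene secure them.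

Step 18
Reactants: 29 tetracyclic cyclopentenone
Product: 31 enol triflate (C11–OSO2CF3, C10=C11, β-H at C9), via ring D lithium enolate 30 (not isolated)
Conditions: Li, t-BuOH (1 equiv), NH3 (l)/THF, −78 °C; isoprene; NH3 evaporated; then PhNTf2, THF, −78 → 0 °C
Reagents that add atoms: N-phenylbis(trifluoromethanesulfonimide), O=S(=O)(N(c1ccccc1)S(=O)(=O)C(F)(F)F)C(F)(F)F
Why: Dissolving-metal conjugate reduction with enolate trapping: the enone takes up two electrons, C9 is protonated axially on ring C from the β face (opposite the angular ester; the alternative would force C10 axial against the C7 silyloxy group), which sets the trans C/D fusion, and the regiodefined lithium enolate is triflated on oxygen, so that no epimerisable ketone is ever formed at C11.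

Step 19
Reactants: 31 enol triflate
Product: 32 ring D alkene (C10=C11; methyl ester; triethylsilyl ether)
Conditions: Pd(OAc)2 (5 mol %), PPh3, HCO2H, n-Bu3N, DMF, 60 °C
Reagents that add atoms: none
Why: Palladium-catalysed formate reduction of an enol triflate (oxidative addition, formate exchange, loss of CO2, C–H reductive elimination) removes the former carbonyl oxygen and leaves the C10=C11 alkene.

Step 20
Reactants: 32 ring D alkene
Product: 33 tertiary alcohol (C10=C11; methyl ester; free C7 hydroxyl)
Conditions: Bu4NF, THF, 23 → 50 °C
Reagents that add atoms: none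
Why: Fluoride-mediated desilylation of the tertiary silyl ether; with the enone gone the free carbinol can no longer fragment, and the small β-hydroxyl opens the β face for the next step.

Step 21
Reactants: 33 tertiary alcohol
Product: 34 sesterfisheric acid methyl ester
Conditions: H2 (1 atm), PtO2, EtOAc, 23 °C
Reagents that add atoms: none
Why: Heterogeneous catalytic hydrogenation (syn addition) of the trisubstituted C10=C11 alkene from the β face, opposite the angular α ester that covers ring D, sets C10 with β-H and α-isopropyl (cis to the ester); the tetrasubstituted C5=C6 alkene is too hindered to react.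

Step 22
Reactants: 34 sesterfisheric acid methyl ester
Product: 35 sesterfisheric acid
Conditions: NaSEt, DMF, 100 °C; then aq. HCl to pH 4, 0 °C
Reagents that add atoms: none
Why: SN2 demethylation of the ester by thiolate attack at the methyl carbon, which sidesteps the hindered neopentyl-type acyl carbon and avoids the acid that would ionise the tertiary allylic alcohol, gives the carboxylate and, after mild acidification, sesterfisheric acid.

**Compound list**

1 | methyl hydrogen (R)-3-methylglutarate [(3R)-5-methoxy-3-methyl-5-oxopentanoic acid] | OC(=O)C[C@@H](C)CC(=O)OC | starting material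
2 | (3S)-5-hydroxy-3-methylpentanoic acid (lithium salt until acidification) | OC(=O)C[C@@H](C)CCO | intermediate
3 | (4S)-4-methyloxan-2-one | O=C1C[C@@H](C)CCO1 | intermediate
4 | (4S)-4-methyloxan-2-ol (lactol, both anomers) | OC1C[C@@H](C)CCO1 | intermediate
5 | (3R)-3-methylhex-5-en-1-ol | C=CC[C@@H](C)CCO | intermediate
6 | (4R)-6-iodo-4-methylhex-1-ene | C=CC[C@@H](C)CCI | intermediate
7 | (R)-pulegone | C[C@@H]1CCC(=C(C)C)C(=O)C1 | starting material
8 | pulegone dibromide [(5R)-2-bromo-2-(2-bromopropan-2-yl)-5-methylcyclohexan-1-one, C2 epimers] | C[C@@H]1CCC(Br)(C(C)(C)Br)C(=O)C1 | intermediate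
9 | methyl pulegenate [methyl (2R)-2-methyl-5-(propan-2-ylidene)cyclopentane-1-carboxylate, C1 epimers] | CC(C)=C1CC[C@@H](C)C1C(=O)OC | intermediate
10 | secondary ozonide [methyl (7R)-3,3,7-trimethyl-1,2,4-trioxaspiro[4.4]nonane-6-carboxylate] | CC1(C)OOC2(O1)CC[C@@H](C)C2C(=O)OC | intermediate
11 | methyl (1S,2R)-2-methyl-5-oxocyclopentane-1-carboxylate (trans) | O=C1CC[C@@H](C)[C@@H]1C(=O)OC | intermediate
12 | methyl (2R)-2-methyl-1-[(3S)-3-methylhex-5-en-1-yl]-5-oxocyclopentane-1-carboxylate (C1 epimers) | O=C1CC[C@@H](C)C1(CC[C@H](C)CC=C)C(=O)OC | intermediate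
13 | (2S,3R)-3-methyl-2-[(3S)-3-methylhex-5-en-1-yl]cyclopentan-1-one | O=C1CC[C@@H](C)[C@@H]1CC[C@H](C)CC=C | intermediate
14 | isopropenylmagnesium bromide | CC(=C)[Mg]Br | starting material
15 | (1R,2S,3R)-3-methyl-2-[(3S)-3-methylhex-5-en-1-yl]-1-(prop-1-en-2-yl)cyclopentan-1-ol | C=C(C)[C@@]1(O)CC[C@@H](C)[C@@H]1CC[C@H](C)CC=C | intermediate
16 | (1R,5S,8S,9R,2Z)-2,5,9-trimethylbicyclo[6.3.0]undec-2-en-1-ol (OH on C5; C6=C7) | O[C@]12CC[C@@H](C)[C@@H]1CC[C@H](C)C/C=C\2C | intermediate
17 | AB enone, (5S,8S,9R)-2,5,9-trimethylbicyclo[6.3.0]undec-1-en-3-one (C7=O; C5=C6) | C/C1=C2\CC[C@@H](C)[C@@H]2CC[C@H](C)CC1=O | intermediate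
18 | methyl 2-(bromomethyl)acrylate | C=C(CBr)C(=O)OC | starting material
19 | lithium enolate of 17 (C7–OLi; C7=C15) | [Li]O/C1=C/[C@@H](C)CC[C@H]2[C@H](C)CC/C2=C1\C | intermediate
20 | methyl 2-{[(4R,5S,8S,9R)-2,5,9-trimethyl-3-oxobicyclo[6.3.0]undec-1-en-4-yl]methyl}prop-2-enoate (arm on C15 β) | C/C1=C2\CC[C@@H](C)[C@@H]2CC[C@H](C)[C@@H](CC(=C)C(=O)OC)C1=O | intermediate
21 | 3-methylbut-1-yne | CC(C)C#C | starting material
22 | lithium 3-methylbut-1-yn-1-ide | CC(C)C#C[Li] | intermediate
23 | 4-methylpent-2-yn-1-ol | CC(C)C#CCO | intermediate
24 | 1-bromo-4-methylpent-2-yne | CC(C)C#CCBr | intermediate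
25 | bromo(4-methylpenta-1,2-dien-3-yl)zinc (allenylzinc bromide) | CC(C)C([Zn]Br)=C=C | intermediate
26 | tertiary homopropargylic alcohol (C7: β-OH, α-(4-methylpent-2-yn-1-yl); C15: β-(2-methoxycarbonylallyl)) | C/C1=C2\CC[C@@H](C)[C@@H]2CC[C@H](C)[C@@H](CC(=C)C(=O)OC)[C@@]1(CC#CC(C)C)O | intermediate
27 | triethylsilyl ether of 26 (AB-bicyclic 1,7-enyne) | C/C1=C2\CC[C@@H](C)[C@@H]2CC[C@H](C)[C@@H](CC(=C)C(=O)OC)[C@@]1(CC#CC(C)C)O[Si](CC)(CC)CC | intermediate
28 | carbon monoxide | [C-]#[O+] | starting material
29 | tetracyclic cyclopentenone (C9=C10, isopropyl on C10, C11=O, α-CO2CH3 on C13, β-OSiEt3 on C7, α-H at C15) | C/C1=C2\CC[C@@H](C)[C@@H]2CC[C@H](C)[C@H]2C[C@@]3(C(=O)OC)CC(=O)C(C(C)C)=C3C[C@]12O[Si](CC)(CC)CC | intermediate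
30 | ring D lithium enolate (C11–OLi, C10=C11, β-H at C9) | C/C1=C2\CC[C@@H](C)[C@@H]2CC[C@H](C)[C@H]2C[C@@]3(C(=O)OC)CC(O[Li])=C(C(C)C)[C@@H]3C[C@]12O[Si](CC)(CC)CC | intermediate
31 | enol triflate (C11–OSO2CF3, C10=C11) | C/C1=C2\CC[C@@H](C)[C@@H]2CC[C@H](C)[C@H]2C[C@@]3(C(=O)OC)CC(OS(=O)(=O)C(F)(F)F)=C(C(C)C)[C@@H]3C[C@]12O[Si](CC)(CC)CC | intermediate
32 | ring D alkene (C10=C11), methyl ester, triethylsilyl ether | C/C1=C2\CC[C@@H](C)[C@@H]2CC[C@H](C)[C@H]2C[C@@]3(C(=O)OC)CC=C(C(C)C)[C@@H]3C[C@]12O[Si](CC)(CC)CC | intermediate
33 | ring D alkene (C10=C11), methyl ester, free C7 hydroxyl | C/C1=C2\CC[C@@H](C)[C@@H]2CC[C@H](C)[C@H]2C[C@@]3(C(=O)OC)CC=C(C(C)C)[C@@H]3C[C@]12O | intermediate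
34 | sesterfisheric acid methyl ester | C/C1=C2\CC[C@@H](C)[C@@H]2CC[C@H](C)[C@H]2C[C@@]3(C(=O)OC)CC[C@H](C(C)C)[C@@H]3C[C@]12O | intermediate
35 | sesterfisheric acid | C/C1=C2\CC[C@@H](C)[C@@H]2CC[C@H](C)[C@H]2C[C@@]3(C(=O)O)CC[C@H](C(C)C)[C@@H]3C[C@]12O | target

**Step count and risk**

Total: 22 steps. Longest linear sequence: 18 steps (1 → 35 through steps 1–4, 7–12 and 15–22). The pulegone branch (steps 5–6) and the alkyne branch (steps 13–14) are convergent.

Steps most likely to fail:

Step 17. The electron-poor, 1,1-disubstituted acrylate alkene may insert too slowly into the cobalt–alkyne complex, so that the complex decomposes or the alkyne is merely reduced, or the boat-like mode may compete and erode selectivity at C13. Fallback (from 27, back at 29): the ester is taken out of conjugation before the cyclisation. Reduction of 27 with i-Bu2AlH gives the allylic alcohol enyne F1, whose electron-neutral alkene should undergo the same cobalt-catalysed Pauson–Khand cyclisation to the hydroxymethyl enone F2 (the CH2OH arm takes the axial α site for the same reason as the ester). Dess–Martin oxidation gives the angular aldehyde F3, Pinnick oxidation the acid F4, and trimethylsilyldiazomethane returns the methyl ester 29.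

Step 10. Closure onto the hindered isopropenyl group next to the quaternary carbinol may be slower than cross-metathesis of the terminal alkene, so that dimers and oligomers form in place of the cyclooctene. Fallback (from 13, back at 17): the C6 methyl is left out of the metathesis. Vinylmagnesium bromide adds to 13 to give the vinyl carbinol F5, and ring-closing metathesis then forms only a disubstituted cyclooctene, the bicyclic allylic alcohol F6. The same chromium-mediated oxidative transposition gives the enone F7 lacking the C6 methyl, α-iodination with I2 and pyridine gives the α-iodoenone F8, and palladium-catalysed Negishi coupling with methylzinc chloride installs the methyl group to give 17.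

Step 15. The substituted organozinc may react through its propargylic form (bonding at the isopropyl-bearing carbon, which gives an allenyl carbinol), or so slowly at the hindered ketone that the zinc alkoxide lactonises onto the ester; attack syn to the C15 arm is a further hazard that the fallback does not address. Fallback (from 20, back at 27): the isopropyl group is attached after the carbinol is made. Zinc-mediated addition of the parent propargyl bromide, which reacts faster and cleanly through the allenyl form, gives the terminal homopropargylic alcohol F9, and silylation as in step 16 gives the terminal alkyne silyl ether F10. A nickel-catalysed Sonogashira-type coupling of the terminal alkyne with 2-iodopropane (Ni(cod)2, a pybox ligand, CuI, Cs2CO3) then gives 27.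

Further compounds
F1 | step 17 | allylic alcohol enyne (27 with CH2OH in place of CO2CH3) | C/C1=C2\CC[C@@H](C)[C@@H]2CC[C@H](C)[C@@H](CC(=C)CO)[C@@]1(CC#CC(C)C)O[Si](CC)(CC)CC
F2 | step 17 | hydroxymethyl enone (29 with α-CH2OH on C13) | C/C1=C2\CC[C@@H](C)[C@@H]2CC[C@H](C)[C@H]2C[C@@]3(CO)CC(=O)C(C(C)C)=C3C[C@]12O[Si](CC)(CC)CC
F3 | step 17 | angular aldehyde (29 with α-CHO on C13) | C/C1=C2\CC[C@@H](C)[C@@H]2CC[C@H](C)[C@H]2C[C@@]3(C=O)CC(=O)C(C(C)C)=C3C[C@]12O[Si](CC)(CC)CC
F4 | step 17 | angular acid (29 with α-CO2H on C13) | C/C1=C2\CC[C@@H](C)[C@@H]2CC[C@H](C)[C@H]2C[C@@]3(C(=O)O)CC(=O)C(C(C)C)=C3C[C@]12O[Si](CC)(CC)CC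
F5 | step 10 | vinyl carbinol, (1S,2S,3R)-1-ethenyl-3-methyl-2-[(3S)-3-methylhex-5-en-1-yl]cyclopentan-1-ol | C=C[C@@]1(O)CC[C@@H](C)[C@@H]1CC[C@H](C)CC=C
F6 | step 10 | bicyclic allylic alcohol lacking the C6 methyl (OH on C5; C6=C7, Z) | O[C@]12CC[C@@H](C)[C@@H]1CC[C@H](C)C/C=C\2
F7 | step 10 | enone lacking the C6 methyl (C7=O; C5=C6) | O=C1C[C@@H](C)CC[C@H]2[C@H](C)CC/C2=C/1
F8 | step 10 | α-iodoenone (iodine on C6) | O=C1C[C@@H](C)CC[C@H]2[C@H](C)CC/C2=C/1I
F9 | step 15 | terminal homopropargylic alcohol (26 with prop-2-yn-1-yl on C7) | C/C1=C2\CC[C@@H](C)[C@@H]2CC[C@H](C)[C@@H](CC(=C)C(=O)OC)[C@@]1(CC#C)O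
F10 | step 15 | triethylsilyl ether of F9 | C/C1=C2\CC[C@@H](C)[C@@H]2CC[C@H](C)[C@@H](CC(=C)C(=O)OC)[C@@]1(CC#C)O[Si](CC)(CC)CC
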